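**Plan**
- Cuts, in retrosynthetic order: the allyl–O bond at C3 and the CH3–O bond at C9; then O11–C10a of ring C, with ring D taken back to a cyclohexa-2,5-dienone (OH on C6b, C=O at C9) and from there to a 4-hydroxyphenyl group; then C11a–H (ketone), O5–C6 and C6–C6a (C6 from formaldehyde); last the O–CMe2 and C2–CH2 bonds of ring E.
- Forward order: ring E is annulated onto the ring A/ring D deoxybenzoin, ring B follows (isoflavanone), ring C closes last while ring D is dearomatised and then rearomatised; O-methylation at C9 and deallylation at C3 finish.
- Stereochemistry: C6a and C11a are both set in one Ru–TsDPEN transfer hydrogenation under dynamic kinetic resolution, giving the cis-(3S,4S)-isoflavan-4-ol. The carbinol oxygen becomes O11 with its C–O bond intact, so the cis-(6aS,11aS) fusion is carried through unchanged.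
- Enabling feature: in ring D, O11 sits on C10a, ortho to C6b and meta to the C9 oxygen. This is the pattern left when a 4-hydroxycyclohexa-2,5-dienone centred on C6b takes an oxygen nucleophile at a β-carbon and then loses the C6b hydroxyl as water.

Key step: step 6

Remark: the SMILES is read as the cis-fused (6aS,11aS) pterocarpan; isoflavonoid numbering is used for 9–11 and pterocarpan numbering from 12 on (ring A = trioxygenated benzene ring, B = pyran, C = dihydrofuran, D = second six-membered carbocycle, E = dimethyldihydropyran).

**Step 1**
Reactants: 1 1-(2,4,6-trihydroxyphenyl)-2-(4-hydroxyphenyl)ethanone; 2 allyl bromide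
Product: 3 1-(4-allyloxy-2,6-dihydroxyphenyl)-2-(4-hydroxyphenyl)ethanone
Conditions: allyl bromide (1.0 equiv), K2CO3 (1.0 equiv), acetone, rt
Reagents that add atoms: allyl bromide 2, C=CCBr
Why: Williamson etherification with one equivalent of weak base should alkylate only the ring A hydroxyl para to the ketone, the most acidic one (vinylogous carboxylic acid), because the two ortho hydroxyls are hydrogen-bonded to the carbonyl and the ring D phenol is distinctly less acidic.

**Step 2**
Reactants: 3 1-(4-allyloxy-2,6-dihydroxyphenyl)-2-(4-hydroxyphenyl)ethanone; 4 2-methylbut-3-en-2-ol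
Product: 6 1-(5-allyloxy-7-hydroxy-2,2-dimethylchroman-8-yl)-2-(4-hydroxyphenyl)ethanone, via C-prenyl phenol 5 (not isolated)
Conditions: 2-methylbut-3-en-2-ol (1.1 equiv), BF3·OEt2, 1,4-dioxane, rt; then p-TsOH·H2O (cat.), toluene, 80 °C
Reagents that add atoms: 2-methylbut-3-en-2-ol 4, CC(C)(O)C=C
Why: Friedel–Crafts prenylation of the acylphloroglucinol ring at one of its two equivalent free positions is followed by acid-catalysed Markovnikov hydroalkoxylation of the prenyl double bond, and since the para oxygen is blocked as its allyl ether only the neighbouring ortho hydroxyl can close ring E, which fixes the oxygen-on-C1, carbon-on-C2 orientation of the target.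

**Step 3**
Reactants: 6 1-(5-allyloxy-7-hydroxy-2,2-dimethylchroman-8-yl)-2-(4-hydroxyphenyl)ethanone
Product: 9 rac-7-allyloxy-4′-hydroxyisoflavanone bearing a 2,2-dimethyldihydropyran ring across C5–C6 (ring oxygen on C5), via Mannich base 7 (not isolated), via α-methylene ketone 8 (not isolated)
Conditions: (CH2O)n, Et2NH, MeOH, reflux
Reagents that add atoms: paraformaldehyde (as formaldehyde), C=O
Why: Mannich reaction at the benzylic α-carbon, β-elimination of diethylamine to the 2-aryl enone and 6-endo-trig oxa-Michael addition of the remaining ortho hydroxyl close ring B (the formaldehyde annulation of 2-hydroxydeoxybenzoins to isoflavanones); C3 is formed racemic and is resolved dynamically in step 4.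

**Step 4**
Reactants: 9 rac-isoflavanone
Product: 10 (3S,4S)-7-allyloxy-4′-hydroxyisoflavan-4-ol with ring E across C5–C6 (3-aryl and 4-OH cis)
Conditions: RuCl(p-cymene)[(S,S)-TsDPEN] (3 mol %), HCO2H/Et3N (5:2), EtOAc, 40 °C
Reagents that add atoms: none
Why: Noyori–Ikariya asymmetric transfer hydrogenation under dynamic kinetic resolution: C3 of the α-aryl ketone epimerises through its enol in the amine/formate buffer, and the (S,S)-catalyst, which for aryl ketones gives the (S)-carbinol, should reduce the 3S ketone faster with hydride entering anti to the ring D aryl group, so the cis-(3S,4S) alcohol results and both stereocentres of the target are set here.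

**Step 5**
Reactants: 10 (3S,4S)-cis-isoflavan-4-ol
Product: 11 (3S,4S)-7-allyloxy-3-(1-hydroxy-4-oxocyclohexa-2,5-dien-1-yl)chroman-4-ol carrying ring E across C5–C6 (p-quinol)
Conditions: PhI(OAc)2 (1.05 equiv), MeCN/H2O (4:1), 0 °C; NaHCO3 work-up, crude product taken on
Reagents that add atoms: water, O
Why: Oxidative dearomatisation of a para-alkylphenol by trivalent iodine: ligand exchange of the ring D phenol at iodine and loss of iodobenzene make the para carbon electrophilic and water adds there to give the p-quinol, while ring A offers no free phenol to the oxidant and the C4 hydroxyl could reach the para carbon only through a four-membered ring; the quinol carbon is not stereogenic and C3 and C4 are untouched.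

**Step 6**
Reactants: 11 p-quinol
Product: 13 (6aS,11aS)-3-allyloxy-9-hydroxypterocarpan carrying ring E across C1–C2 (ring oxygen on C1), via oxa-Michael adduct 12 (not isolated)
Conditions: DBU (0.2 equiv), CH2Cl2, 0 °C to rt; then p-TsOH·H2O (0.5 equiv), rt to 40 °C
Reagents that add atoms: none
Why: Under DBU the secondary C11a hydroxyl adds in conjugate fashion to a β-carbon of the cross-conjugated dienone, forming O11–C10a; the acid then enolises the remaining enone, protonates the tertiary C6b hydroxyl, water leaves, H10a is lost and the resulting cyclohexa-2,4-dienone tautomerises to the C9 phenol. The closest known reaction type is the intramolecular oxa-Michael addition of hydroxyalkyl p-quinols followed by acid-promoted dehydrative aromatisation of the 4-hydroxycyclohexenone to a 6-hydroxy-2,3-dihydrobenzofuran. Ring C closes in the 5-exo-trig mode; ring D is not closed but regains aromaticity. No stereocentre of the product is created: C6b and C10a are stereogenic only in 12, attack at either diastereotopic β-carbon leads to the same phenol, and C6a and C11a keep their configuration because neither their C–H bonds nor the C11a–O bond is broken. The step needs dehydration to win over a quinol-type 1,2-shift and over destructive ionisation of the benzylic C–O bond; this is secured by closing ring C under base before any acid is admitted, so the acid meets a mono-enone that cannot undergo a dienone–phenol shift. A C11a cation, should it form, can re-close only to the cis-fused ring, and the tertiary quinol hydroxyl cannot compete as nucleophile since it would have to form a three-membered ring.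

**Step 7**
Reactants: 13 3-allyloxy-9-hydroxypterocarpan
Product: 14 (6aS,11aS)-3-allyloxy-9-methoxypterocarpan carrying ring E across C1–C2
Conditions: MeI, K2CO3, acetone, rt to 40 °C
Reagents that add atoms: iodomethane, CI
Why: Williamson O-methylation of the only acidic hydroxyl, the new C9 phenol; nothing else in 13 is alkylated under carbonate and neither stereocentre carries an acidic hydrogen.

**Step 8**
Reactants: 14 3-allyloxy-9-methoxypterocarpan
Product: 15 target (6aS,11aS)-3-hydroxy-9-methoxypterocarpan carrying ring E across C1–C2
Conditions: Pd(PPh3)4 (5 mol %), morpholine, THF, rt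
Reagents that add atoms: none
Why: Tsuji–Trost-type deallylation: zerovalent palladium ionises the aryl allyl ether to a π-allylpalladium complex and the C3 phenoxide, morpholine captures the allyl fragment, and the methyl ether, the benzylic C11a–O11 ether and ring E are inert under these neutral conditions.

**Compound list**
1 | 1-(2,4,6-trihydroxyphenyl)-2-(4-hydroxyphenyl)ethanone | O=C(Cc1ccc(O)cc1)c1c(O)cc(O)cc1O | starting material
2 | allyl bromide | C=CCBr | starting material
3 | 1-(4-allyloxy-2,6-dihydroxyphenyl)-2-(4-hydroxyphenyl)ethanone | O=C(Cc1ccc(O)cc1)c1c(O)cc(OCC=C)cc1O | intermediate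
4 | 2-methylbut-3-en-2-ol | CC(C)(O)C=C | starting material
5 | 1-[4-allyloxy-2,6-dihydroxy-3-(3-methylbut-2-enyl)phenyl]-2-(4-hydroxyphenyl)ethanone (C-prenyl phenol, not isolated) | O=C(Cc1ccc(O)cc1)c1c(O)cc(OCC=C)c(CC=C(C)C)c1O | intermediate
6 | 1-(5-allyloxy-7-hydroxy-2,2-dimethylchroman-8-yl)-2-(4-hydroxyphenyl)ethanone | O=C(Cc1ccc(O)cc1)c1c(O)cc(OCC=C)c2c1OC(C)(C)CC2 | intermediate
7 | racemic Mannich base, 1-(5-allyloxy-7-hydroxy-2,2-dimethylchroman-8-yl)-3-(diethylamino)-2-(4-hydroxyphenyl)propan-1-one (not isolated) | O=C(C(CN(CC)CC)c1ccc(O)cc1)c1c(O)cc(OCC=C)c2c1OC(C)(C)CC2 | intermediate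
8 | α-methylene ketone, 1-(5-allyloxy-7-hydroxy-2,2-dimethylchroman-8-yl)-2-(4-hydroxyphenyl)prop-2-en-1-one (not isolated) | O=C(C(=C)c1ccc(O)cc1)c1c(O)cc(OCC=C)c2c1OC(C)(C)CC2 | intermediate
9 | rac-7-allyloxy-4′-hydroxyisoflavanone with a 2,2-dimethyldihydropyran ring across C5–C6 (ring oxygen on C5, CH2 on C6) | O=C1C(c2ccc(O)cc2)COc2cc(OCC=C)c3c(c21)OC(C)(C)CC3 | intermediate
10 | (3S,4S)-7-allyloxy-4′-hydroxyisoflavan-4-ol with the same ring E, 3-aryl and 4-OH cis | O[C@@H]1c2c(cc(OCC=C)c3c2OC(C)(C)CC3)OC[C@@H]1c1ccc(O)cc1 | intermediate
11 | (3S,4S)-7-allyloxy-3-(1-hydroxy-4-oxocyclohexa-2,5-dien-1-yl)chroman-4-ol with the same ring E (p-quinol) | O[C@@H]1c2c(cc(OCC=C)c3c2OC(C)(C)CC3)OC[C@@H]1C1(O)C=CC(=O)C=C1 | intermediate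
12 | oxa-Michael adduct (not isolated): 3-allyloxy-6b-hydroxy-6b,10,10a-trihydropterocarpan-9-one with ring E, ring C cis-fused to ring D (6b-OH and 10a-H cis); drawn as the (6aS,6bS,10aR,11aS) isomer with ring D anti to ring B across ring C, the C6b/C10a epimer leading to the same product | O=C1C=C[C@@]2(O)[C@@H](C1)O[C@@H]1c3c(cc(OCC=C)c4c3OC(C)(C)CC4)OC[C@H]21 | intermediate
13 | (6aS,11aS)-3-allyloxy-9-hydroxypterocarpan with ring E across C1–C2 (ring oxygen on C1) | Oc1ccc2c(c1)O[C@@H]1c3c(cc(OCC=C)c4c3OC(C)(C)CC4)OC[C@H]21 | intermediate
14 | (6aS,11aS)-3-allyloxy-9-methoxypterocarpan with ring E across C1–C2 | COc1ccc2c(c1)O[C@@H]1c3c(cc(OCC=C)c4c3OC(C)(C)CC4)OC[C@H]21 | intermediate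
15 | (6aS,11aS)-3-hydroxy-9-methoxypterocarpan with ring E across C1–C2 (CNP0207547.1) | COc1ccc2c(c1)O[C@@H]1c3c(cc(O)c4c3OC(C)(C)CC4)OC[C@H]21 | target

Total step count: 8. Longest linear sequence: 8 steps (1 to 15).

**Steps most likely to fail**

Step 6. The acid stage may divert the material: the doubly ortho-oxygenated benzylic C11a–O bond may ionise and lose H6a, or a quinol-type 1,2-shift may follow retro-addition, before the C6b hydroxyl leaves. The fallback separates dehydration from ring closure and uses no acid. It sets out from 11: DBU alone gives the oxa-Michael adduct 12, which is now isolated. Methyl N-(triethylammoniosulfonyl)carbamate (Burgess reagent) in THF at rt to 50 °C converts the tertiary hydroxyl into the C6b sulfamate ester F1. Its only β-hydrogen, H10a, is cis to the leaving group, so thermal syn-elimination should give the ring D cyclohexa-2,4-dienone, which tautomerises to phenol 13, where the route is rejoined.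

Step 5. Trivalent iodine may attack the electron-rich ring A, acetate may compete with water for the oxidised ring D, or the acetic acid released may ionise the C4 carbinol. The fallback brings in the oxygen with singlet oxygen under basic conditions. It sets out from 10: KHSO5 (as 2KHSO5·KHSO4·K2SO4) and NaHCO3 in MeCN/H2O should convert the ring D phenolate into the 4-hydroperoxycyclohexadienone F2. Me2S added to the same flask reduces the hydroperoxide to p-quinol 11, where the route is rejoined.

Step 4. Hydride transfer to the electron-rich, doubly ortho-oxygenated ketone may be too slow, or C3 may epimerise too slowly for a clean dynamic resolution, which would erode cis- and enantioselectivity. The fallback divides stereocontrol between the substrate and a separation. It sets out from 9: LiBH(s-Bu)3 in THF at −78 °C should deliver hydride to the face away from the C3 aryl group and give the cis alcohol as a racemate, that is 10 together with its mirror image, the (3R,4R)-alcohol F3. Chromatography on a chiral stationary phase then provides 10, where the route is rejoined.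

**Further compounds**
F1 | step 6 | C6b O-[N-(methoxycarbonyl)sulfamoyl] ester of adduct 12 (formed as its triethylammonium salt) | O=C1C=C[C@@]2(OS(=O)(=O)NC(=O)OC)[C@@H](C1)O[C@@H]1c3c(cc(OCC=C)c4c3OC(C)(C)CC4)OC[C@H]21
F2 | step 5 | (3S,4S)-7-allyloxy-3-(1-hydroperoxy-4-oxocyclohexa-2,5-dien-1-yl)chroman-4-ol with ring E | O[C@@H]1c2c(cc(OCC=C)c3c2OC(C)(C)CC3)OC[C@@H]1C1(OO)C=CC(=O)C=C1
F3 | step 4 | (3R,4R)-7-allyloxy-4′-hydroxyisoflavan-4-ol with ring E, mirror image of 10 | O[C@H]1c2c(cc(OCC=C)c3c2OC(C)(C)CC3)OC[C@H]1c1ccc(O)cc1
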